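**Plan**

- Ring A is a cyclohexene whose trisubstituted C(Br)=CH bond lies between the CMe2 carbon and the CHBr carbon; this is the one bond of the carbocycle that alkene metathesis can make, so ring A is cut there.
- Retrosynthetic cuts, in order: the allylic C–Br bond (from the alcohol, with inversion); the acetal C–O bond of the oxetane (lactol plus tertiary alcohol); C(Br)=CH of ring A (metathesis); C–CH3 of the tertiary carbinol; the bond from the spiro carbon to the carbinol chain (aldol); the spiro carbon–CMe2 bond (Nicholas reaction).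
- Forward order: butyrolactone ring, then the CMe2–C(Br)=CH2 arm, then the aldol that creates the quaternary carbon, methyl addition, ring A by metathesis, lactol, oxetane, and last the second bromine.
- Stereochemistry: the isopropenyl-bearing carbon comes from a CBS reduction; the quaternary carbon from an aldol anti to that group; the secondary carbinol from (R)-but-3-ene-1,2-diol; the tertiary carbinol from chelation-controlled MeMgBr addition; the acetal carbon is fixed by the cis-fused four-membered ring; the CHBr centre arises by SN2 inversion.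

Key step: step 14

Assumption: in the oxazaborolidine reduction (step 3) the isopropenyl group is taken to act as the large ketone substituent, as α-branched alkenyl groups generally do.

**Route**

Step 1
Reactants: 1 2-bromopropene; 2 succinic anhydride
Product: 4 5-methyl-4-oxohex-5-enoic acid, via isopropenylmagnesium bromide 3 (not isolated)
Conditions: Mg, THF, reflux; then added slowly to 2, THF, −78 °C; aq. HCl
Reagents that add atoms: none
Why: Grignard acylation of a cyclic anhydride, in which inverse addition at low temperature keeps the alkenylmagnesium reagent limiting so that the γ-keto acid, not the double-addition lactone, should prevail.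

Step 2
Reactants: 4 5-methyl-4-oxohex-5-enoic acid
Product: 5 methyl 5-methyl-4-oxohex-5-enoate
Conditions: MeI, K2CO3, DMF, rt
Reagents that add atoms: iodomethane, CI
Why: SN2 O-alkylation of the carboxylate gives the ester, which is needed because a free acid would consume the borane of the next step.

Step 3
Reactants: 5 methyl 5-methyl-4-oxohex-5-enoate
Product: 7 (R)-5-(prop-1-en-2-yl)dihydrofuran-2(3H)-one, via hydroxy ester 6 (not isolated)
Conditions: (S)-2-methyl-CBS-oxazaborolidine (10 mol %), catecholborane, toluene, −78 °C; then PPTS (cat.), CH2Cl2, rt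
Reagents that add atoms: none
Why: Corey–Bakshi–Shibata reduction, in which the (S)-oxazaborolidine binds the enone with isopropenyl as the large group and delivers hydride to give the (R)-carbinol, which then lactonizes under mild acid with loss of methanol.

Step 4
Reactants: 8 2-methylbut-3-yn-2-ol
Product: 9 hexacarbonyl(μ-2-methylbut-3-yn-2-ol)dicobalt
Conditions: Co2(CO)8, CH2Cl2, rt
Reagents that add atoms: dicobalt octacarbonyl, O=C=[Co](=C=O)(=C=O)(=C=O)[Co](=C=O)(=C=O)(=C=O)=C=O
Why: Alkyne complexation with Co2(CO)8 (two CO are displaced) is the standard entry to Nicholas chemistry and makes the tertiary propargylic alcohol a precursor of a stabilized cation.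

Step 5
Reactants: 7 (R)-5-(prop-1-en-2-yl)dihydrofuran-2(3H)-one; 9 hexacarbonyl(μ-2-methylbut-3-yn-2-ol)dicobalt
Product: 11 Co2(CO)6 complex of (5R)-3-(2-methylbut-3-yn-2-yl)-5-(prop-1-en-2-yl)dihydrofuran-2(3H)-one, via silyl ketene acetal 10 (not isolated)
Conditions: LiN(i-Pr)2, THF, −78 °C, then Me3SiCl; solvent change to CH2Cl2; 9, BF3·OEt2, −78 → −20 °C
Reagents that add atoms: none
Why: Nicholas reaction, in which BF3 ionizes the hydroxyl of 9 to the Co2(CO)6-stabilized tertiary propargylic cation and the silyl ketene acetal captures it at carbon, the reliable way to attach a tertiary propargyl group to a lactone α-carbon; the C3 configuration formed here is erased in step 11.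

Step 6
Reactants: 11 Co2(CO)6 complex of the propargylated lactone
Product: 12 (5R)-3-(2-methylbut-3-yn-2-yl)-5-(prop-1-en-2-yl)dihydrofuran-2(3H)-one (C3 epimers)
Conditions: (NH4)2Ce(NO3)6, acetone, 0 °C
Reagents that add atoms: none
Why: Oxidative decomplexation by tetravalent cerium strips the cobalt carbonyl unit and frees the terminal alkyne without touching the lactone or the isopropenyl group.

Step 7
Reactants: 12 (5R)-3-(2-methylbut-3-yn-2-yl)-5-(prop-1-en-2-yl)dihydrofuran-2(3H)-one
Product: 14 (5R)-3-(3-bromo-2-methylbut-3-en-2-yl)-5-(prop-1-en-2-yl)dihydrofuran-2(3H)-one (C3 epimers), via alkenylborane 13 (not isolated)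
Conditions: B-bromo-9-BBN, CH2Cl2, 0 °C; then AcOH, 0 °C → rt
Reagents that add atoms: B-bromo-9-borabicyclo[3.3.1]nonane, BrB1C2CCCC1CCC2
Why: Bromoboration of a terminal alkyne adds boron and bromine cis with bromine on the internal carbon, and protonolysis of the alkenyl–boron bond by acetic acid leaves the 2-bromo-1-alkene, while alkenes and esters are inert to this reagent under these conditions.

Step 8
Reactants: 15 (R)-but-3-ene-1,2-diol
Product: 16 (4R)-2-(4-methoxyphenyl)-4-vinyl-1,3-dioxolane (acetal epimers)
Conditions: 4-MeOC6H4CH(OMe)2, PPTS (cat.), CH2Cl2, rt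
Reagents that add atoms: 4-methoxybenzaldehyde dimethyl acetal, COc1ccc(C(OC)OC)cc1
Why: Acid-catalysed transacetalization of a 1,2-diol gives the p-methoxybenzylidene acetal, and both acetal epimers serve in the next step.

Step 9
Reactants: 16 (4R)-2-(4-methoxyphenyl)-4-vinyl-1,3-dioxolane
Product: 17 (R)-2-(4-methoxybenzyloxy)but-3-en-1-ol
Conditions: i-Bu2AlH, CH2Cl2, −78 → 0 °C; aq. potassium sodium tartrate
Reagents that add atoms: none
Why: Regioselective reductive opening of a p-methoxybenzylidene acetal, in which aluminium binds the less hindered primary oxygen and hydride delivery leaves the PMB ether on the secondary oxygen.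

Step 10
Reactants: 17 (R)-2-(4-methoxybenzyloxy)but-3-en-1-ol
Product: 18 (R)-2-(4-methoxybenzyloxy)but-3-enal
Conditions: Dess–Martin periodinane, NaHCO3, CH2Cl2, 0 °C; used at once
Reagents that add atoms: none
Why: Dess–Martin oxidation under buffered, non-basic conditions should give the α-alkoxy-β,γ-unsaturated aldehyde without racemization or double-bond migration, provided it is used immediately.

Step 11
Reactants: 14 (5R)-3-(3-bromo-2-methylbut-3-en-2-yl)-5-(prop-1-en-2-yl)dihydrofuran-2(3H)-one; 18 (R)-2-(4-methoxybenzyloxy)but-3-enal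
Product: 20 (3S,5R)-3-(3-bromo-2-methylbut-3-en-2-yl)-3-[(2R)-1-hydroxy-2-(4-methoxybenzyloxy)but-3-en-1-yl]-5-(prop-1-en-2-yl)dihydrofuran-2(3H)-one (carbinol epimers), via lithium enolate 19 (not isolated)
Conditions: LiN(i-Pr)2, THF, −78 → −40 °C; then 18, −78 °C; AcOH quench at −78 °C
Reagents that add atoms: none
Why: Lithium enolate aldol addition, in which the enolate is planar at C3 and the aldehyde should approach anti to the C5 isopropenyl group (the 1,3-induction typical of 5-substituted butyrolactone enolates), setting the quaternary centre with the new chain trans to isopropenyl, while the carbinol epimers converge in step 12.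

Step 12
Reactants: 20 aldol adduct
Product: 21 (3S,5R)-3-(3-bromo-2-methylbut-3-en-2-yl)-3-[(2R)-2-(4-methoxybenzyloxy)but-3-enoyl]-5-(prop-1-en-2-yl)dihydrofuran-2(3H)-one
Conditions: Dess–Martin periodinane, NaHCO3, CH2Cl2, 0 °C → rt
Reagents that add atoms: none
Why: Dess–Martin oxidation of a hindered secondary alcohol, in which the quaternary α-carbon excludes enolization between the two carbonyls and the near-neutral medium should preserve the α-alkoxy stereocentre.

Step 13
Reactants: 21 β-keto lactone
Product: 22 (3S,5R)-3-(3-bromo-2-methylbut-3-en-2-yl)-3-[(2S,3R)-2-hydroxy-3-(4-methoxybenzyloxy)pent-4-en-2-yl]-5-(prop-1-en-2-yl)dihydrofuran-2(3H)-one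
Conditions: MeMgBr, CH2Cl2/Et2O, −78 °C; aq. NH4Cl
Reagents that add atoms: methylmagnesium bromide, C[Mg]Br
Why: Chelation-controlled Grignard addition, in which magnesium bridges the ketone oxygen and the α-OPMB oxygen (Cram chelate) and can also bind the lactone carbonyl, and both chelates expose the same ketone face (the side of the hydrogen on the OPMB carbon and of the ring CH2, away from the CMe2 arm), so methyl should enter there and give the (S)-tertiary carbinol syn to the OPMB group.

Step 14
Reactants: 22 spiro-lactone precursor carrying the 2-bromoallyl arm and the vinyl carbinol arm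
Product: 23 (3R,5S,9R,10S)-7-bromo-10-hydroxy-9-(4-methoxybenzyloxy)-6,6,10-trimethyl-3-(prop-1-en-2-yl)-2-oxaspiro[4.5]dec-7-en-1-one
Conditions: second-generation Grubbs catalyst RuCl2(=CHPh)(PCy3)(H2IMes) (10 mol %), toluene (0.005 M), 80 °C, argon sparge
Reagents that add atoms: none
Why: Ring-closing olefin metathesis by the Chauvin mechanism: the ruthenium benzylidene exchanges onto the monosubstituted vinyl group, the new alkylidene adds intramolecularly across the 1,1-disubstituted bromoalkene with ruthenium on the CH2 terminus, and cycloreversion of the ruthenacyclobutane releases the C(Br)=CH bond of ring A and Ru=CH2, which carries the chain after loss of ethylene. The closest known reaction type is diene ring-closing metathesis to cycloalkenyl halides, well established for chlorides and fluorides and shown for bromides only in a narrow range. Ring A closes as a six-membered carbocycle through this intramolecular [2+2] cycloaddition and cycloreversion, helped by the two quaternary carbons and the tertiary carbinol in the four-atom tether (Thorpe–Ingold effect). No stereocentre is formed and the new alkene is necessarily cis within the ring. The step needs site selectivity for the vinyl and 2-bromoallyl pair over the isopropenyl group and a regiochemistry that never places bromine on the carbene carbon: the catalyst can load only at the vinyl group because both 1,1-disubstituted alkenes are too hindered for intermolecular attack (the bromoalkene sits on the CMe2 carbon), closure onto isopropenyl would need a bridged seven-membered ring, and ruthenium on CH2 is the only orientation the tether allows for a six-membered ring.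

Step 15
Reactants: 23 bromocyclohexene spiro-lactone
Product: 24 (3R,5S,9R,10S)-7-bromo-9-(4-methoxybenzyloxy)-6,6,10-trimethyl-3-(prop-1-en-2-yl)-2-oxaspiro[4.5]dec-7-ene-1,10-diol (lactol, anomers)
Conditions: i-Bu2AlH (2.5 equiv), CH2Cl2, −78 °C; aq. potassium sodium tartrate
Reagents that add atoms: none
Why: Low-temperature i-Bu2AlH reduction of a lactone stops at the aluminium hemiacetal, which gives the lactol on work-up, and the neopentyl position of the carbonyl disfavours over-reduction.

Step 16
Reactants: 24 hydroxy lactol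
Product: 25 (1S,3R,5S,9R,10S)-7-bromo-1,10-epoxy-9-(4-methoxybenzyloxy)-6,6,10-trimethyl-3-(prop-1-en-2-yl)-2-oxaspiro[4.5]dec-7-ene (oxetane acetal)
Conditions: PPh3, DIAD, toluene, 0 °C → rt
Reagents that add atoms: none
Why: Mitsunobu-type cyclodehydration of a 1,3-diol in which one hydroxyl is a lactol (a known way to strained bicyclic oxetane acetals): the anomeric hydroxyl is activated as the oxyphosphonium, ionizes to an oxocarbenium ion that has no α-hydrogen to lose, and is trapped by the tertiary hydroxyl held next to it by the quaternary carbon, under neutral conditions the acetal should survive, with the acetal configuration dictated by the cis fusion of the four-membered ring.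

Step 17
Reactants: 25 PMB-protected oxetane acetal
Product: 26 (1S,3R,5S,9R,10S)-7-bromo-1,10-epoxy-6,6,10-trimethyl-3-(prop-1-en-2-yl)-2-oxaspiro[4.5]dec-7-en-9-ol
Conditions: DDQ, CH2Cl2/pH 7 buffer (KH2PO4/Na2HPO4), 0 °C
Reagents that add atoms: none
Why: Oxidative PMB cleavage by DDQ proceeds by hydride abstraction from the electron-rich benzyl ether and hydrolysis of the oxocarbenium ion, and in buffered medium it should leave the alkenes, the bromoalkene and the acetal untouched.

Step 18
Reactants: 26 allylic alcohol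
Product: 27 (1S,3R,5S,9S,10S)-7,9-dibromo-1,10-epoxy-6,6,10-trimethyl-3-(prop-1-en-2-yl)-2-oxaspiro[4.5]dec-7-ene (target, CNP0141320.1)
Conditions: CBr4, P(n-C8H17)3, 2,6-di-tert-butylpyridine, toluene, 0 → 60 °C
Reagents that add atoms: tetrabromomethane, BrC(Br)(Br)Br
Why: Appel-type bromination, in which bromide displaces the alkoxyphosphonium group by SN2 with inversion (SN2′ is blocked because the far alkene terminus carries bromine and a quaternary neighbour), which places bromine anti to the oxetane oxygen as in the target.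

**Compound list**

1 | 2-bromopropene | C=C(C)Br | starting material
2 | succinic anhydride | O=C1CCC(=O)O1 | starting material
3 | isopropenylmagnesium bromide | C=C(C)[Mg]Br | intermediate
4 | 5-methyl-4-oxohex-5-enoic acid | C=C(C)C(=O)CCC(=O)O | intermediate
5 | methyl 5-methyl-4-oxohex-5-enoate | C=C(C)C(=O)CCC(=O)OC | intermediate
6 | methyl (R)-4-hydroxy-5-methylhex-5-enoate | C=C(C)[C@H](O)CCC(=O)OC | intermediate
7 | (R)-5-(prop-1-en-2-yl)dihydrofuran-2(3H)-one | C=C(C)[C@H]1CCC(=O)O1 | intermediate
8 | 2-methylbut-3-yn-2-ol | CC(C)(O)C#C | starting material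
9 | hexacarbonyl(μ-2-methylbut-3-yn-2-ol)dicobalt | CC(C)(O)C12[CH]3[Co]1(=C=O)(=C=O)(=C=O)[Co]23(=C=O)(=C=O)=C=O | intermediate
10 | (R)-trimethyl{[5-(prop-1-en-2-yl)-4,5-dihydrofuran-2-yl]oxy}silane | C=C(C)[C@H]1CC=C(O[Si](C)(C)C)O1 | intermediate
11 | Co2(CO)6 complex of (5R)-3-(2-methylbut-3-yn-2-yl)-5-(prop-1-en-2-yl)dihydrofuran-2(3H)-one (C3 epimers) | C=C(C)[C@H]1CC(C(=O)O1)C(C)(C)C23[CH]4[Co]2(=C=O)(=C=O)(=C=O)[Co]34(=C=O)(=C=O)=C=O | intermediate
12 | (5R)-3-(2-methylbut-3-yn-2-yl)-5-(prop-1-en-2-yl)dihydrofuran-2(3H)-one (C3 epimers) | C=C(C)[C@H]1CC(C(=O)O1)C(C)(C)C#C | intermediate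
13 | (Z)-2-bromoalkenyl-9-BBN adduct of 12 (boron and bromine cis) | C=C(C)[C@H]1CC(C(=O)O1)C(C)(C)/C(Br)=C/B1C2CCCC1CCC2 | intermediate
14 | (5R)-3-(3-bromo-2-methylbut-3-en-2-yl)-5-(prop-1-en-2-yl)dihydrofuran-2(3H)-one (C3 epimers) | C=C(C)[C@H]1CC(C(=O)O1)C(C)(C)C(Br)=C | intermediate
15 | (R)-but-3-ene-1,2-diol | OC[C@H](O)C=C | starting material
16 | (4R)-2-(4-methoxyphenyl)-4-vinyl-1,3-dioxolane (acetal epimers) | C=C[C@H]1OC(c2ccc(OC)cc2)OC1 | intermediate
17 | (R)-2-(4-methoxybenzyloxy)but-3-en-1-ol | OC[C@H](OCc1ccc(OC)cc1)C=C | intermediate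
18 | (R)-2-(4-methoxybenzyloxy)but-3-enal | O=C[C@H](OCc1ccc(OC)cc1)C=C | intermediate
19 | lithium enolate of 14 | C=C(C)[C@H]1CC(C(C)(C)C(Br)=C)=C(O[Li])O1 | intermediate
20 | (3S,5R)-3-(3-bromo-2-methylbut-3-en-2-yl)-3-[(2R)-1-hydroxy-2-(4-methoxybenzyloxy)but-3-en-1-yl]-5-(prop-1-en-2-yl)dihydrofuran-2(3H)-one (carbinol epimers) | C=C(C)[C@H]1C[C@@](C(=O)O1)(C(O)[C@H](OCc2ccc(OC)cc2)C=C)C(C)(C)C(Br)=C | intermediate
21 | (3S,5R)-3-(3-bromo-2-methylbut-3-en-2-yl)-3-[(2R)-2-(4-methoxybenzyloxy)but-3-enoyl]-5-(prop-1-en-2-yl)dihydrofuran-2(3H)-one | C=C(C)[C@H]1C[C@@](C(=O)O1)(C(=O)[C@H](OCc2ccc(OC)cc2)C=C)C(C)(C)C(Br)=C | intermediate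
22 | (3S,5R)-3-(3-bromo-2-methylbut-3-en-2-yl)-3-[(2S,3R)-2-hydroxy-3-(4-methoxybenzyloxy)pent-4-en-2-yl]-5-(prop-1-en-2-yl)dihydrofuran-2(3H)-one | C=C(C)[C@H]1C[C@@](C(=O)O1)([C@](C)(O)[C@H](OCc2ccc(OC)cc2)C=C)C(C)(C)C(Br)=C | intermediate
23 | (3R,5S,9R,10S)-7-bromo-10-hydroxy-9-(4-methoxybenzyloxy)-6,6,10-trimethyl-3-(prop-1-en-2-yl)-2-oxaspiro[4.5]dec-7-en-1-one | C=C(C)[C@H]1C[C@@]2(C(=O)O1)[C@](C)(O)[C@H](OCc3ccc(OC)cc3)C=C(Br)C2(C)C | intermediate
24 | (3R,5S,9R,10S)-7-bromo-9-(4-methoxybenzyloxy)-6,6,10-trimethyl-3-(prop-1-en-2-yl)-2-oxaspiro[4.5]dec-7-ene-1,10-diol (anomers) | C=C(C)[C@H]1C[C@@]2(C(O)O1)[C@](C)(O)[C@H](OCc3ccc(OC)cc3)C=C(Br)C2(C)C | intermediate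
25 | (1S,3R,5S,9R,10S)-7-bromo-1,10-epoxy-9-(4-methoxybenzyloxy)-6,6,10-trimethyl-3-(prop-1-en-2-yl)-2-oxaspiro[4.5]dec-7-ene | C=C(C)[C@H]1C[C@@]23[C@@H](O1)O[C@]2(C)[C@H](OCc4ccc(OC)cc4)C=C(Br)C3(C)C | intermediate
26 | (1S,3R,5S,9R,10S)-7-bromo-1,10-epoxy-6,6,10-trimethyl-3-(prop-1-en-2-yl)-2-oxaspiro[4.5]dec-7-en-9-ol | C=C(C)[C@H]1C[C@@]23[C@@H](O1)O[C@]2(C)[C@H](O)C=C(Br)C3(C)C | intermediate
27 | (1S,3R,5S,9S,10S)-7,9-dibromo-1,10-epoxy-6,6,10-trimethyl-3-(prop-1-en-2-yl)-2-oxaspiro[4.5]dec-7-ene | C=C(C)[C@H]1C[C@@]23[C@@H](O1)O[C@]2(C)[C@@H](Br)C=C(Br)C3(C)C | target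

**Step count and risks**

Total steps: 18. Longest linear sequence: 14 steps (steps 1–3, 5–7 and 11–18).

Steps most likely to fail:

1. Step 14. The alkenyl bromide may deactivate the ruthenium carbene, or turnover on the hindered, electron-poor alkene may be slower than catalyst decay, so that ring A does not close. The fallback sets out from 22 and changes the alkene partner. Miyaura borylation (B2pin2, Pd(dppf)Cl2, KOAc, dioxane, 80 °C) would convert the alkenyl bromide into the diene pinacol boronate F1. Ring-closing metathesis of F1 with the same ruthenium catalyst, a well-established closure for 1-substituted vinyl boronates, would give the cyclic alkenyl boronate F2. CuBr2 in MeOH/H2O would then replace boron by bromine, and the route is rejoined at 23.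

2. Step 16. The activated lactol may not be intercepted by the hindered tertiary hydroxyl (return to lactol or loss of the tertiary alcohol by elimination), or the strained acetal may re-open. The fallback sets out from 24 and separates activation from closure. Cl3CCN with K2CO3 in CH2Cl2 would give the anomeric trichloroacetimidate F3, the lactol hydroxyl being the more acidic and less hindered one. Catalytic TMSOTf with 4 Å molecular sieves at −78 °C, quenched with Et3N, would then trigger an intramolecular Schmidt glycosylation by the tertiary hydroxyl, and the route is rejoined at 25.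

3. Step 18. Backside attack at the allylic carbon, which is flanked by the fully substituted oxetane carbon, may be slow, so that ionization erodes the inversion or HBr cleaves the acetal. The fallback sets out from 23 and introduces the bromide before the acetal exists, through a tethered leaving group. DDQ would give the diol lactone F4, and SOCl2 with pyridine the cyclic sulfite F5. LiBr in DMF would open the sulfite at the allylic carbon with inversion, and dilute acid would release SO2 to give the bromohydrin lactone F6. i-Bu2AlH at −78 °C would give the bromo lactol F7. PPh3/DIAD, premixed so that no free phosphine meets the allylic bromide, would close the oxetane, and the route is rejoined at 27.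

**Further compounds**

F1 | step 14 | (3S,5R)-3-[(2S,3R)-2-hydroxy-3-(4-methoxybenzyloxy)pent-4-en-2-yl]-3-[2-methyl-3-(4,4,5,5-tetramethyl-1,3,2-dioxaborolan-2-yl)but-3-en-2-yl]-5-(prop-1-en-2-yl)dihydrofuran-2(3H)-one | C=C(C)[C@H]1C[C@@](C(=O)O1)([C@](C)(O)[C@H](OCc2ccc(OC)cc2)C=C)C(C)(C)C(=C)B3OC(C)(C)C(C)(C)O3
F2 | step 14 | (3R,5S,9R,10S)-10-hydroxy-9-(4-methoxybenzyloxy)-6,6,10-trimethyl-3-(prop-1-en-2-yl)-7-(4,4,5,5-tetramethyl-1,3,2-dioxaborolan-2-yl)-2-oxaspiro[4.5]dec-7-en-1-one | C=C(C)[C@H]1C[C@@]2(C(=O)O1)[C@](C)(O)[C@H](OCc3ccc(OC)cc3)C=C(B4OC(C)(C)C(C)(C)O4)C2(C)C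
F3 | step 16 | (3R,5S,9R,10S)-7-bromo-10-hydroxy-9-(4-methoxybenzyloxy)-6,6,10-trimethyl-3-(prop-1-en-2-yl)-2-oxaspiro[4.5]dec-7-en-1-yl 2,2,2-trichloroacetimidate (anomers) | C=C(C)[C@H]1C[C@@]2(C(OC(=N)C(Cl)(Cl)Cl)O1)[C@](C)(O)[C@H](OCc3ccc(OC)cc3)C=C(Br)C2(C)C
F4 | step 18 | (3R,5S,9R,10S)-7-bromo-9,10-dihydroxy-6,6,10-trimethyl-3-(prop-1-en-2-yl)-2-oxaspiro[4.5]dec-7-en-1-one | C=C(C)[C@H]1C[C@@]2(C(=O)O1)[C@](C)(O)[C@H](O)C=C(Br)C2(C)C
F5 | step 18 | cyclic sulfite (9,10-O-sulfinyl derivative) of F4, sulfur epimers | C=C(C)[C@H]1C[C@@]2(C(=O)O1)[C@]3(C)OS(=O)O[C@@H]3C=C(Br)C2(C)C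
F6 | step 18 | (3R,5S,9S,10S)-7,9-dibromo-10-hydroxy-6,6,10-trimethyl-3-(prop-1-en-2-yl)-2-oxaspiro[4.5]dec-7-en-1-one | C=C(C)[C@H]1C[C@@]2(C(=O)O1)[C@](C)(O)[C@@H](Br)C=C(Br)C2(C)C
F7 | step 18 | (3R,5S,9S,10S)-7,9-dibromo-6,6,10-trimethyl-3-(prop-1-en-2-yl)-2-oxaspiro[4.5]dec-7-ene-1,10-diol (anomers) | C=C(C)[C@H]1C[C@@]2(C(O)O1)[C@](C)(O)[C@@H](Br)C=C(Br)C2(C)C
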